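The easy mistake with the south run is to take its plateau of 92 % target for what the next flask reaches, when that plateau belongs to a charge with c(partner) = 48 mM.

the same everywhere: substrate 20 mM
- south: partner 48 mM; temperature 90 °C; run made earlier
- Wednesday's: partner 24.0 mM; temperature 90 °C; time 15 min
- Tuesday's: partner 24.0 mM; at 60 °C until 10 min, from then on at 90 °C; time 15 min
- Saturday's: partner 24.0 mM; temperature 60 °C; time 15 min

south run (percent of the substrate charged)

| time / min | target / % |
|---|---|
| 0.667 | 72 |
| 1.33 | 84 |
| 2.00 | 90 |
| 2.50 | 90 |
| 3.00 | 92 |
| 4.00 | 92 |
| 5.00 | 90 |

(each reading ± 1.5 percentage points)

1. the flask with the highest amount of target, in percent of the substrate charged ("all alike" if they lie within 1.5 percentage points) (Wednesday's / Tuesday's / Saturday's / all alike)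
2. final target, as a percentage of the substrate charged, in Wednesday's
3. final target, as a percentage of the substrate charged, in Tuesday's
4. final target, as a percentage of the substrate charged, in Saturday's

- a species is counted by the substrate in it: one homo dimer counts as two
- the earlier runs were read with a standard deviation of 1.5 percentage points
- what may be going on: substrate + partner -> target; 2 substrate -> homo dimer
- the earlier runs do not show what temperature does; that part of a forecast is a guess

My own reckoning starts from the first reading of the south run. Of the 92 % that the plateau reading promised, 20 percentage points was still to come at 0.667 min, so if partner is treated as standing still (pseudo-first-order), a substrate lifetime, the time for a fall by a factor e, is 0.437 min. If that lifetime scales inversely with partner, c(partner) = 24.0 mM stretches it to 0.874 min, and Wednesday's gets 17.2 lifetimes in its 15 min. This number of substrate lifetimes in a run, the lifetime count, is what I carry; it says whether a flask has had time, and it gives no yield.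

Two chemists read that count differently. The clock-reader argues that Wednesday's is long finished, that the south run's share carries over, so that it ends near 92 %, and that flasks held at 60 °C get fewer lifetimes and trail it. The share-counter answers that a finished flask has still to be divided between target and homo dimer, and that less partner tilts this competition towards the homo dimer. Hers is the forecast: 82 % in Wednesday's, 83 % in Tuesday's, 74 % in Saturday's, with most in Tuesday's. Of Tuesday's she says: “It should match Wednesday's at full conversion, or do slightly better if dimerisation has the higher activation energy, which is my guess.”

The simulation gives 76.1 % in Wednesday's, 81.8 % in Tuesday's and 76.7 % in Saturday's, so Tuesday's holds most. The clock-reader loses, and the forecast stands 5.9 points too high on Wednesday's.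

    substrate + partner → target, rate k1*[substrate]*[partner]^1.5 (k = 4.67 M⁻¹·⁵ s⁻¹, Ea = 38.0 kJ mol⁻¹)
    2 substrate → homo dimer (k = 0.180 M⁻¹ s⁻¹, Ea = 70.0 kJ mol⁻¹)
    (constants at 90 °C)

The count of 17.2 was right that Wednesday's had time: ten times as long gives 76.7 %, so the length of the run is not what holds it at 76.1 %, and the main reason is the homo dimer step, without which Wednesday's ends at 95.1 %. The clock-reader keeps the cool stretch of Tuesday's: at 7.50 min the substrate left gives Tuesday's a count of 1.42 against 3.37 in Wednesday's, itself short of the 8.58 my lifetime allowed, and Wednesday's then holds 73.3 % target, more than Tuesday's 65.7 %.

Readings and results were computed from invented constants.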